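(The rate constants are invented; the run is a simulation.)

I began with the easy step: I treated the dissolving solid in this flask as a steady feed into a tank with two outlets, and asked where one dissolved unit ends up.

solid substrate 0.80 M; time 10 min

    starting material → target (k1 = 0.17 s⁻¹)
    starting material → intermediate A (k2 = 0.27 s⁻¹)
    intermediate A ⇌ intermediate B (K3 = 0.11, k3 = 0.14 s⁻¹)
    target → over-reaction product (k4 = 0.078 s⁻¹)
    starting material + target → side product (k5 = 0.0095 L mol⁻¹ s⁻¹)
    solid substrate ⇌ starting material, rate k6*(cs6 - [starting material]) while solid is left; crystals form when [starting material] > cs6 (cs6 = 0.29 M, k6 = 0.21 s⁻¹)

- percent here means solid substrate units held: one side product counts as two
- solid substrate is a solid; its amount is given per volume of the solution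
- at the start none of the solid substrate is in solution
- what has only dissolved of solid substrate counts as not reacted
- the reaction counts as stopped when no species that holds the solid substrate changes by six tenths of a point or more over the second half of the time
- run time (flask): 10 min

* why nothing more happens at 10 min, or that something still does (for what has run out or reacted, a solid counts together with what of it has only dissolved) (all of the solid substrate has reacted / it is still moving / forward and back rates have come level)
* the intermediate A standing at 10 min, as a percentage of the solid substrate charged

With the dissolving and the two outlets of starting material, I put the dissolved level c where feed balanced drain, at 0.0937 M. That made the feed 0.0412 M s⁻¹, so I reckoned the solid to last 19.4 s. The outlets respond in 2.27 s, much faster than that, so c followed the feed, and each dissolved unit met a fork. Its branch to intermediate A took 61.4%.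

Next I added the exchange between intermediate A and intermediate B. It relaxes in 0.708 s, far shorter than 10 min, so I let the pair reach balance, with 90.1% of it as intermediate A. The product of these two fractions is the standing share f, the part of the charge that ends as intermediate A: 55.3%. Neither solubility nor charge stands in it.

The over-reaction step takes target, not starting material, but the side step drains starting material, so I put the first answer back in. In this picture target could climb to a ceiling of 0.204 M, but with a time constant of 12.8 s I reckoned its average during dissolving at 48.5% of that. I therefore reckoned the side step to divert 0.214% of the starting material, which took f to 55.2%. Since 19.4 s is far shorter than 10 min, I expected the charge to have reacted long before the reading.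

The forecast said all of the solid substrate has reacted and gave 55.2%, reasoning that “the target has long since turned into over-reaction product by 10 min, so nothing is still changing”.

The simulation of the flask gave all of the solid substrate has reacted and 55.2%, with starting material at 0% at 10.0 min. At 0.149 min in the flask, starting material went to intermediate A 1.6 times as fast as to target; this ratio is the fork's selectivity factor. The half-life of starting material by the side step was then 14 min, far longer than the 0.0263 min reckoned from the two outlets together. For the same flask read at 25 min, f of 55.3%, less the side step, came to 55.2%, and the reading was 55.2% intermediate A.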